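**Plan**
1. The retrosynthesis first cuts the two aryl–CH2 bonds C6–C1″ and C8–C1‴ on the A ring (both prenyl groups at once), which leads back to a 6,8-diiodoflavanone.
2. It then cuts the 2,2-dimethylpyran on the B ring (O4′–CMe2 and C3′–CH=) and finally the two C–I bonds, arriving at (S)-liquiritigenin.
3. Forward: the chroman-4-one (A/C rings) is bought. Iodination marks C6 and C8, the pyran ring is annulated onto 4′-OH/C3′ of the B ring, and the two prenyl chains are joined last.
4. Enabling feature: C6 and C8 of the A ring are the two carbons ortho to the C7 hydroxyl (and para/ortho to the ring oxygen O1), where electrophilic iodination goes. The two iodines also block the 7-OH, so the pyran can only form on the B ring.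
5. Stereochemistry: the only stereocentre, C2 (S), comes from the chiral pool and is never touched; every step is neutral or weakly acidic to avoid ring-opening racemisation.

Key step: step 3

Assumption: commercial (S)-liquiritigenin is taken as the enantiomerically pure (2S) natural product. Because 4′-hydroxyflavanones racemise by ring opening in base, its optical purity and that of 5 and 9 should be checked by chiral HPLC.

**Step 1**
Reactants: 1 (S)-liquiritigenin; 2 N-iodosuccinimide
Product: 5 (2S)-7-hydroxy-2-(4-hydroxyphenyl)-6,8-diiodochroman-4-one, via 6-iodoliquiritigenin 3 (not isolated), via 8-iodoliquiritigenin 4 (not isolated)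
Conditions: NIS (2.1 equiv), DMF, 0 °C to rt, dark; aq. Na2S2O3 quench
Reagents that add atoms: N-iodosuccinimide (2), O=C1CCC(=O)N1I
Why: Electrophilic aromatic iodination should favour the A ring, because C6 and C8 are each ortho to the acidic 7-OH and para or ortho to O1 (a doubly oxygen-activated, resorcinol-type ring) whereas the B ring has one donor, and the neutral, base-free reagent should leave the pyranone ring closed so that C2 stays S.

**Step 2**
Reactants: 5 (2S)-7-hydroxy-2-(4-hydroxyphenyl)-6,8-diiodochroman-4-one; 6 3-methylbut-2-enal
Product: 9 (2S)-7-hydroxy-6,8-diiodo-2-(2,2-dimethyl-2H-chromen-6-yl)chroman-4-one, via B-ring benzodioxaborin 7 (not isolated), via ortho-quinone methide 8 (not isolated)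
Conditions: 6 (2 equiv), PhB(OH)2 (1.0 equiv, template, returned as the free acid on aqueous work-up), EtCO2H (cat.), toluene, reflux, Dean–Stark
Reagents that add atoms: 3-methylbut-2-enal (6), CC(C)=CC=O
Why: Boronic-acid-templated ortho-hydroxyalkylation of a phenol by an enal, thermal extrusion to an ortho-quinone methide and oxa-6π electrocyclisation is a known one-pot 2H-chromene annulation, and in 5 only the 4′-OH has a free ortho carbon (C3′) because the 7-OH is flanked by iodine on both sides, while the weakly acidic, base-free medium should spare C2 and the C–I bonds.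

**Step 3**
Reactants: 9 (2S)-7-hydroxy-6,8-diiodo-2-(2,2-dimethyl-2H-chromen-6-yl)chroman-4-one; 10 tributyl(3-methylbut-2-enyl)stannane
Product: 13 (2S)-7-hydroxy-2-(2,2-dimethyl-2H-chromen-6-yl)-6,8-bis(3-methylbut-2-enyl)chroman-4-one, via 8-iodo-6-prenyl monocoupled flavanone 11 (not isolated), via 6-iodo-8-prenyl monocoupled flavanone 12 (not isolated)
Conditions: 10 (4 equiv), Pd(PPh3)4 (10 mol %), DMF, 90 °C, degassed, dark; aq. KF work-up
Reagents that add atoms: tributyl(3-methylbut-2-enyl)stannane (10), CC(C)=CC[Sn](CCCC)(CCCC)CCCC
Why: Pd(0) inserts into each aryl C–I bond, the prenyl group passes from tin to palladium, and the aryl(allyl)palladium(II) species reductively eliminates to form the C6–CH2 and C8–CH2 bonds in turn, the monoiodides 11 and 12 reacting on in the same flask. This is the Stille (Migita–Kosugi–Stille) coupling of aryl iodides with allylic stannanes, a known reaction used here twice on one ring. No ring closes and no stereocentre is created; C2 should be carried through unchanged because the medium is neutral and base-free and the B-ring oxygen, now an ether inside the chromene, can no longer open the C2–O1 bond through a quinone methide. The selectivity needed is linear (CH2-bound) rather than branched (1,1-dimethylallyl) attachment: under PPh3 ligation the σ/π-allylpalladium intermediate equilibrates and should couple at its unsubstituted terminus, since bond formation at the quaternary end next to an ortho,ortho-disubstituted aryl is sterically disfavoured. Complete twofold coupling is supported by the high reactivity of C–I bonds in oxidative addition and by excess 10, which also covers stannane lost to protonolysis by the acidic 7-OH (any O–Sn bond is cleaved in the fluoride work-up). The ring positions of both chains are fixed beforehand by the iodine atoms, so no regiochemical question about the A ring arises here.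

**Compound list**
1 | (S)-liquiritigenin, (2S)-7-hydroxy-2-(4-hydroxyphenyl)chroman-4-one | Oc1ccc2c(c1)O[C@H](c1ccc(O)cc1)CC2=O | starting material
2 | N-iodosuccinimide | O=C1CCC(=O)N1I | starting material
3 | (2S)-7-hydroxy-2-(4-hydroxyphenyl)-6-iodochroman-4-one | Ic1cc2c(cc1O)O[C@H](c1ccc(O)cc1)CC2=O | intermediate (not isolated)
4 | (2S)-7-hydroxy-2-(4-hydroxyphenyl)-8-iodochroman-4-one | Oc1ccc2c(c1I)O[C@H](c1ccc(O)cc1)CC2=O | intermediate (not isolated)
5 | (2S)-7-hydroxy-2-(4-hydroxyphenyl)-6,8-diiodochroman-4-one | Ic1cc2c(c(I)c1O)O[C@H](c1ccc(O)cc1)CC2=O | intermediate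
6 | 3-methylbut-2-enal | CC(C)=CC=O | starting material
7 | (2S)-7-hydroxy-6,8-diiodo-2-[4-(2-methylprop-1-enyl)-2-phenyl-4H-1,3,2-benzodioxaborin-6-yl]chroman-4-one (either configuration at the dioxaborin C4) | Ic1cc2c(c(I)c1O)O[C@H](c1ccc3OB(c4ccccc4)OC(C=C(C)C)c3c1)CC2=O | intermediate (not isolated)
8 | (2S)-7-hydroxy-6,8-diiodo-2-[3-(3-methylbut-2-enylidene)-4-oxocyclohexa-1,5-dien-1-yl]chroman-4-one | Ic1cc2c(c(I)c1O)O[C@H](C1=CC(=CC=C(C)C)C(=O)C=C1)CC2=O | intermediate (not isolated)
9 | (2S)-7-hydroxy-6,8-diiodo-2-(2,2-dimethyl-2H-chromen-6-yl)chroman-4-one | Ic1cc2c(c(I)c1O)O[C@H](c1ccc3c(c1)C=CC(C)(C)O3)CC2=O | intermediate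
10 | tributyl(3-methylbut-2-enyl)stannane | CC(C)=CC[Sn](CCCC)(CCCC)CCCC | starting material
11 | (2S)-7-hydroxy-8-iodo-6-(3-methylbut-2-enyl)-2-(2,2-dimethyl-2H-chromen-6-yl)chroman-4-one | CC(C)=CCc1cc2c(c(I)c1O)O[C@H](c1ccc3c(c1)C=CC(C)(C)O3)CC2=O | intermediate (not isolated)
12 | (2S)-7-hydroxy-6-iodo-8-(3-methylbut-2-enyl)-2-(2,2-dimethyl-2H-chromen-6-yl)chroman-4-one | Ic1cc2c(c(CC=C(C)C)c1O)O[C@H](c1ccc3c(c1)C=CC(C)(C)O3)CC2=O | intermediate (not isolated)
13 | (2S)-7-hydroxy-2-(2,2-dimethyl-2H-chromen-6-yl)-6,8-bis(3-methylbut-2-enyl)chroman-4-one, the 6,8-diprenylated lespeflorin flavanone | CC(C)=CCc1cc2c(c(CC=C(C)C)c1O)O[C@H](c1ccc3c(c1)C=CC(C)(C)O3)CC2=O | target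

Total step count: 3
Longest linear sequence: 3 steps (1 → 5 → 9 → 13)

**Steps most likely to fail**

Step 2 (chromene annulation). The B ring is a non-activated para-alkylphenol, so ortho-hydroxyalkylation may be slow. Self-condensation of the enal and heat-induced ring-opening racemisation at C2 could then compete. The fallback sets out from 5 and swaps the condensation for an O-alkylation/sigmatropic sequence. Copper-catalysed alkylation of the 4′-OH with 3-chloro-3-methylbut-1-yne (DBU, cat. CuCl2, MeCN, 0 °C, short reaction time) should give (2S)-7-hydroxy-6,8-diiodo-2-[4-(2-methylbut-3-yn-2-yloxy)phenyl]chroman-4-one F1. The 7-oxygen, wedged between two iodines, should not accept the tertiary propargyl group, and its ionised form should disfavour opening of the C2–O1 bond. Heating F1 in xylene at about 135 °C should trigger aromatic Claisen rearrangement, 1,5-hydrogen shift to the same quinone methide 8 and 6π closure, coming back to the route at 9.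

Step 1 (diiodination). Ring selectivity may be lost, with iodination spilling over to C3′/C5′ of the B ring before the A ring has taken up its second iodine. The fallback sets out from 1 and deactivates the B ring by acylation. Acetylation (Ac2O, pyridine, 0 °C) should give (S)-liquiritigenin 7,4′-di-O-acetate F2. The more labile 7-O-acetate, the ester of the more acidic phenol, is then removed selectively (PhSH, imidazole, NMP, 0 °C) to give (2S)-4-(7-hydroxy-4-oxochroman-2-yl)phenyl acetate F3. NIS (2.1 equiv, DMF) should now iodinate only the A ring, giving (2S)-4-(7-hydroxy-6,8-diiodo-4-oxochroman-2-yl)phenyl acetate F4. Acid methanolysis (AcCl cat., MeOH, rt) removes the remaining acetate without base and returns to the route at 5.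

Step 3 (double Stille prenylation). Allyl transposition on palladium could give branched (1,1-dimethylallyl) attachment. Protodeiodination, or stalling after the first coupling at the more crowded C8–I bond, would lower the material throughput. The fallback sets out from 9 and separates C–C bond formation from installation of the trisubstituted alkene. Twofold Stille coupling with allyltributylstannane (Pd(PPh3)4, DMF, 90 °C), where no α/γ question exists, should give (2S)-6,8-diallyl-7-hydroxy-2-(2,2-dimethyl-2H-chromen-6-yl)chroman-4-one F5. Double olefin cross-metathesis of F5 with 2-methylbut-2-ene (second-generation Grubbs catalyst, CH2Cl2/2-methylbut-2-ene, rt to 35 °C, sealed) should convert both allyl groups into prenyl groups. The hindered, unstrained ring alkene of the chromene should stay out of the metathesis, and the sequence comes back to the route at 13.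

**Further compounds**
F1 | step 2 | (2S)-7-hydroxy-6,8-diiodo-2-[4-(2-methylbut-3-yn-2-yloxy)phenyl]chroman-4-one | Ic1cc2c(c(I)c1O)O[C@H](c1ccc(OC(C)(C)C#C)cc1)CC2=O
F2 | step 1 | (S)-liquiritigenin 7,4′-di-O-acetate | CC(=O)Oc1ccc2c(c1)O[C@H](c1ccc(OC(C)=O)cc1)CC2=O
F3 | step 1 | (2S)-4-(7-hydroxy-4-oxochroman-2-yl)phenyl acetate | Oc1ccc2c(c1)O[C@H](c1ccc(OC(C)=O)cc1)CC2=O
F4 | step 1 | (2S)-4-(7-hydroxy-6,8-diiodo-4-oxochroman-2-yl)phenyl acetate | Ic1cc2c(c(I)c1O)O[C@H](c1ccc(OC(C)=O)cc1)CC2=O
F5 | step 3 | (2S)-6,8-diallyl-7-hydroxy-2-(2,2-dimethyl-2H-chromen-6-yl)chroman-4-one | C=CCc1cc2c(c(CC=C)c1O)O[C@H](c1ccc3c(c1)C=CC(C)(C)O3)CC2=O
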